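The runs were computed with made-up constants; scatter was added.

I read this flask at 50 min, but the cedar run, with the same charges, has been followed to 15.0 min.

| setting | cedar | flask |
|---|---|---|
| substrate | 1 mM | 1.0 mM |
| coupling partner | 2.5 mM | 2.50 mM |
| capture agent | 0.10 mM | 0.100 mM |
| remark | the very flask that is asked about, followed so far |  |
| time |  | 50 min |

cedar run (percent of the substrate charged)

| time / min | substrate / % | target / % |
|---|---|---|
| 1.33 | 63.1 | 5.0 |
| 2.00 | 63.6 | 7.4 |
| 3.00 | 64.1 | 10.8 |
| 4.00 | 64.2 | 14.3 |
| 6.00 | 63.5 | 21.0 |
| 10.0 | 64.1 | 24.4 |
| 15.0 | 62.4 | 27.4 |

(each reading ± 1 percentage point)

* at 50 min, what has stopped the reaction, if anything has (all of the substrate has reacted / it is still moving / the coupling partner has run out first)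
* share of the substrate used up at 50 min
* target at 50 min, in percent of the substrate charged
* trapped intermediate at 50 min, in percent of the substrate charged

- the analysis behind the earlier runs scatters by 1 percentage point, standard deviation
- reactions considered so far: substrate + coupling partner -> open intermediate; open intermediate -> target; coupling partner -> decomposed reagent; open intermediate + capture agent -> trapped intermediate
- the reaction counts as stopped when no species that holds the substrate changes by six tenths of a point or more over the second half of the time

Substrate and coupling partner give open intermediate, which goes on to target or meets capture agent and becomes trapped intermediate; coupling partner also decomposes by itself.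

In cedar the substrate lies flat from the first reading, at a mean fraction left of f = 63.6 %, while target still climbs. So I read cedar's later gain as coming from a pool that is neither substrate nor target, 9.03 % of the substrate at its last reading, and I expect the longer time of this flask to add to target and not to conversion.

Coupling runs with c(substrate)·c(coupling partner), decomposition with c(coupling partner), so c(coupling partner) cancels from their ratio. Counting by the fraction left, from the charges down to zero coupling partner:

c(coupling partner) = c(substrate)·(1 − f) + K·ln(1/f)

K = 4.71 mM

K, the substrate concentration at which both steps take coupling partner equally fast, is a selectivity factor with the unit of a concentration. It is larger than the charged substrate, so in this flask decomposition takes the bigger share from the start. I commit to a conversion of 36.4 %, with the stop coming from the coupling partner's side.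

The forecast says it is still moving, with conversion 36.5 %, target 34.5 % and trapped intermediate 1.8 %, on the ground that “that pool still changes by more than 0.6 points”. On the stop it differs from my reckoning.

The flask gives: the coupling partner has run out first, conversion 36.2 %, target 30.3 %, trapped intermediate 5.82 %.

    substrate + coupling partner → open intermediate (k = 21.0 /M/s)
    open intermediate → target (k = 0.00240 /s)
    coupling partner → decomposed reagent (k = 0.100 /s)
    open intermediate + capture agent → trapped intermediate (k = 6.90 /M/s)

The forecast and the flask part on the stop: this flask ends with 0 % of its coupling partner, and its second half moves by 0.57 percentage points at most. Conversion ends at 36.2 % because decomposition takes the coupling partner; the run without that step reaches 100 %. With K, this flask's conversion sends 2.12 mM into decomposition.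

In the neighbour charged with 10 mM of coupling partner, the same balance with K, solved by putting in f at zero and then the first answer, leaves 14.4 % of the substrate. The computed neighbour keeps 14.6 %.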